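Start from an easy step: if each Z works at its own pace, G should follow the product of Z and time.

| setting | spring | midnight | Saturday's | Sunday's | Thursday's | Monday's |
|---|---|---|---|---|---|---|
| J | 0.020 M | 0.020 M | 0.020 M | 0.020 M | 0.020 M (fed, over 40.0 h) | 0.020 M |
| E | 0.030 M | 0.030 M | 0.0300 M | 0.0300 M | 0.0300 M | 0.0300 M (fed, over 40.0 h) |
| Z | 0.20 mM | 0.40 mM | 0.20 mM | 0.20 mM | 0.20 mM | 0.20 mM |
| remark | run made earlier | run made earlier | one stirred flow tank at steady state, fed with the mixture as stated, mean residence time 50 h | a closed flask charged with all of it at once and left for 50 h | all but J at the start; J goes in evenly over 40.0 h, the run ends at 50 h | all but E at the start; E goes in evenly over 40.0 h, the run ends at 50 h |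
| time |  |  |  | 50 h | 50 h | 50 h |

| run | time / h | G / % |
|---|---|---|
| spring | 1.50 | 0 |
| spring | 5.00 | 3.1 |
| spring | 8.00 | 6.0 |
| spring | 12.0 | 9.5 |
| spring | 20.0 | 15.0 |
| spring | 25.0 | 18.1 |
| spring | 30.0 | 23.7 |
| midnight | 0.833 | 0 |
| midnight | 2.50 | 4.1 |
| midnight | 4.00 | 5.3 |
| midnight | 6.00 | 7.9 |
| midnight | 10.0 | 13.9 |
| midnight | 12.0 | 16.3 |
| midnight | 15.0 | 20.1 |

(readings scatter by 1 percentage point)

- the stated concentrations are those of everything mixed, before any reaction; amounts are the same in each set-up
- steps thought possible: E + Z -> X; X <-> L; J + L -> Q; Q -> Z + G
- the feed brings no volume worth counting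
- the earlier runs were made in a closed, stirred flask

* the set-up with the highest amount of G at the outlet or at the end, in percent of the J put in ("none" if the first two lie within 2 percentage points) (Saturday's / Sunday's / Thursday's / Monday's / none)
* amount of G at the outlet or at the end, in percent of the J put in, Saturday's
* amount of G at the outlet or at the end, in percent of the J put in, Sunday's
* amount of G at the outlet or at the end, in percent of the J put in, Thursday's
* amount of G at the outlet or at the end, in percent of the J put in, Monday's

The midnight run has twice the Z of the spring run for half the time, so their last readings, 23.7% and 20.1%, stand at one product. I take their mean, 21.9%, as G at 30.0 h with 0.20 mM of Z.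

The open question is which concentration sets the order of the rate. Each of J and E enters the steps once, so I bracket Sunday's closed flask between two orders. If neither mattered, the line would run straight to 36.5%, the bound from above. If the rate were first order in both, with E at 1.50 equivalents, G would reach 32.5%, the bound from below.

J is the limiting reagent, and at that mean reading the share of E left is larger than the share of J left. Both runs had 0.020 M of J, so this is a choice and not a reading: my own reckoning lets J set the order, a pseudo-first-order fall, with 0.00824 /h as κ, the fraction of the J present that becomes G each hour at 0.20 mM of Z.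

This gives 33.8% for Sunday's. Saturday's tank gives κ times residence time over one plus that product, 29.2%. Thursday's J, fed evenly, gives 21.5%. Of these reckoned figures Sunday's is the highest, and I give Monday's no number.

The forecast gave 35%, 38%, 37% and 28% in the order asked, with none as best, and said “Feeding J costs little, since it outruns consumption”. Its Sunday's figure stands above my upper bound.

The simulation gives 29.2%, 32.9%, 22.5% and 27.1%, with Sunday's best.

    E + Z → X (k = 0.0430 /M/s)
    X ⇌ L (K = 0.430, k = 0.00120 /s)
    J + L → Q (k = 0.0550 /M/s)
    Q → Z + G (k = 0.0160 /s)

Sunday's result lies inside the bracket, 0.90 percentage points under my figure, and Thursday's lies 1.00 point over mine. Now take a neighbouring flask, Sunday's with 5.0 × 10⁻⁴ M of Z. Scaling κ with Z gives 64.3%. That flask gave 65.4%, with 35% of its J left.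

(The runs stem from a simulated flask for an exercise, noise included.)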